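**Retrosynthetic overview**
- The skeleton is numbered as a eudesmane: C10 (quaternary, methyl), C5 (ring-fusion CH), C1 (CH–CH2Ar), C4 (C(OH)CH3), C7 (isopropenyl); β is the face of the C10 methyl.
- Feature the strategy rests on: C10 and C5 are adjacent ring-fusion carbons flanked by C1 and C4 in ring A. This is the methyl-bearing C=C of 2-methoxy-5-methylbenzoquinone, whose two carbonyls become C1 and C4; a 2-silyloxybutadiene supplies C6–C9 of ring B and marks C7 with oxygen.
- Ring order: ring A is the purchased quinone; ring B is closed by a catalytic asymmetric Diels–Alder reaction (C5–C6 and C9–C10), followed by epimerisation at C5 to the trans fusion; the arene is purchased phloroglucinol.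
- Ring A after the key step: reductive removal of the C3 methoxy group, C4 methylenation and α-face hydration; C1 methylenation, hydroboration and B-alkyl Suzuki coupling for the ArCH2–C1 bond.
- End game: C7 ketone to nitrile to methyl ketone (equilibrated equatorial) to isopropenyl; two ortho-lithiations install isobutyryl and formyl; MOM removal.

Key step: step 2

Assumption: the (S)-configured oxazaborolidine is taken as the catalyst enantiomer that leaves open the quinone face giving C10 as drawn in 5 and 6; the catalyst alone fixes this sense, so its mirror image from (R)-diphenylprolinol would be used, all else unchanged, if the first run showed the opposite sense.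

**Route**

Step 1
Reactants: 1 methyl vinyl ketone; 2 triisopropylsilyl triflate
Product: 3 2-(triisopropylsilyloxy)buta-1,3-diene
Conditions: Et3N, Et2O, 0 °C to rt
Reagents that add atoms: none
Why: Silyl enol ether formation by soft enolisation: the silyl triflate activates the carbonyl and Et3N removes a methyl proton to give the cross-conjugated 2-silyloxydiene; no stereocentre is formed.

Step 2
Reactants: 4 2-methoxy-5-methyl-1,4-benzoquinone; 3 2-(triisopropylsilyloxy)buta-1,3-diene
Product: 6 trans-fused ene-dione silyl enol ether (4aR,8aR)-2-methoxy-4a-methyl-7-(triisopropylsilyloxy)-4a,5,8,8a-tetrahydronaphthalene-1,4-dione, via cis-fused adduct 5 (not isolated)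
Conditions: (S)-3,3-diphenyl-1-(o-tolyl)tetrahydro-1H,3H-pyrrolo[1,2-c][1,3,2]oxazaborole (20 mol %), Tf2NH (20 mol %), CH2Cl2, −78 to −40 °C; then DBU (0.5 equiv), −40 °C to rt
Reagents that add atoms: none
Why: The cationic oxazaborolidine binds the more basic C1 carbonyl (a vinylogous ester through C2=C3–OMe), which makes C5 the electrophilic β-carbon of the methyl-bearing alkene, so the nucleophilic CH2 terminus next to the silyloxy carbon of 3 bonds to C5 and the vinyl terminus bonds to C10 in a concerted asynchronous [4+2]; the closest known reaction type is the chiral oxazaborolidinium-catalysed Diels–Alder reaction of unsymmetrical quinones with 2-silyloxybutadienes. Ring B is closed by this intermolecular [4+2] cycloaddition, which forms C5–C6 and C9–C10 in one event and leaves the silyloxy carbon at C7. The quaternary C10 is set by the catalyst, whose aryl group shields one face of the bound quinone, and suprafacial addition places the C5 hydrogen cis to the C10 methyl in 5. C5 is then set by DBU, which enolises the C4 ketone toward C5 so that reprotonation settles on the trans-fused isomer 6, expected to be the more stable ring fusion; C10 is quaternary and can neither epimerise nor aromatise. The step needs site selectivity (the methoxy group deactivates its own alkene by donation), regioselectivity (secured by catalyst binding at C1 and the polarised diene) and enantioface selectivity (secured by the catalyst).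

Step 3
Reactants: 6 trans-fused ene-dione silyl enol ether
Product: 8 10β-methyl-7-(triisopropylsilyloxy)-5α-Δ7-octalin-1,4-dione, via 3-methoxy-1,4-dione 7 (not isolated)
Conditions: SmI2 (4.5 equiv), THF/MeOH, −78 to 0 °C
Reagents that add atoms: none
Why: Two known SmI2 reductions run in sequence, conjugate reduction of the ene-dione to 7 and then reductive cleavage of the α-methoxy ketone through the C4 ketyl, so C2 and C3 end as CH2; the enolates formed lie on the C3 side of C4, so C5 and C10 are untouched and the silyl enol ether is inert.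

Step 4
Reactants: 8 10β-methyl-7-(triisopropylsilyloxy)-5α-Δ7-octalin-1,4-dione
Product: 9 10β-methyl-4-methylene-7-(triisopropylsilyloxy)-5α-Δ7-octalin-1-one
Conditions: Ph3PCH3Br (1.2 equiv), KHMDS (1.1 equiv), THF, 0 °C; then 8, −40 °C to rt
Reagents that add atoms: methyltriphenylphosphonium bromide, C[P+](c1ccccc1)(c1ccccc1)c1ccccc1.[Br-]
Why: Wittig methylenation that tells the two ketones apart by sterics: C4 has an open equatorial (α) approach, whereas C1 sits next to quaternary C10, whose axial methyl blocks the equatorial approach, so one equivalent of ylide at low temperature should react at C4 only; the trans fusion is the stable one, so reversible enolisation toward C5 should do no harm.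

Step 5
Reactants: 9 10β-methyl-4-methylene-7-(triisopropylsilyloxy)-5α-Δ7-octalin-1-one
Product: 10 10β-methyl-4-methylene-5α-decalin-1,7-dione
Conditions: TBAF, AcOH, THF, 0 °C
Reagents that add atoms: none
Why: Fluoride cleavage of the silyl enol ether with protonation of the enolate at C8 unmasks the C7 ketone, which the silyl group has protected through steps 3 and 4; C5 is no longer α to a carbonyl, so no stereocentre is at risk.

Step 6
Reactants: 10 10β-methyl-4-methylene-5α-decalin-1,7-dione
Product: 11 4α-hydroxy-4β,10β-dimethyl-5α-decalin-1,7-dione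
Conditions: Co(acac)2 (20 mol %), PhSiH3, O2 (1 atm), THF, rt
Reagents that add atoms: dioxygen, O=O
Why: Mukaiyama hydration (hydrogen-atom transfer to the CH2 terminus, trapping of the tertiary C4 radical by O2, reduction of the peroxide by the silane) gives the Markovnikov alcohol; the β face of C4 is 1,3-diaxial to the C10 methyl, so oxygen should add from the α face and give the equatorial 4α-hydroxyl with the axial 4β-methyl.

Step 7
Reactants: 11 4α-hydroxy-4β,10β-dimethyl-5α-decalin-1,7-dione
Product: 12 4α-hydroxy-4β,10β-dimethyl-1-oxo-5α-decalin-7-carbonitrile (C7 epimer mixture)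
Conditions: TosMIC (1.2 equiv), t-BuOK, DME/EtOH, 0 °C to rt
Reagents that add atoms: p-toluenesulfonylmethyl isocyanide, Cc1ccc(cc1)S(=O)(=O)C[N+]#[C-]
Why: Van Leusen reductive cyanation converts the unhindered C7 ketone into the nitrile with one added carbon, while the C1 ketone next to quaternary C10 is expected to stay; C7 forms as an epimer mixture and is set later by equilibration in step 12.

Step 8
Reactants: 12 4α-hydroxy-4β,10β-dimethyl-1-oxo-5α-decalin-7-carbonitrile
Product: 13 4α-hydroxy-4β,10β-dimethyl-1-methylene-5α-decalin-7-carbonitrile (C7 epimer mixture)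
Conditions: Ph3PCH3Br (4 equiv), t-BuOK (3.8 equiv), toluene, 90 °C
Reagents that add atoms: methyltriphenylphosphonium bromide, C[P+](c1ccccc1)(c1ccccc1)c1ccccc1.[Br-]
Why: Wittig methylenation of the hindered C1 ketone under forcing conditions (excess ylide, base kept below the phosphonium salt, hot toluene), which the nitrile and the tertiary alkoxide should tolerate; no stereocentre is formed.

Step 9
Reactants: 14 phloroglucinol
Product: 15 1,3,5-tris(methoxymethoxy)benzene
Conditions: NaH, MOMCl, DMF, 0 °C to rt
Reagents that add atoms: chloromethyl methyl ether, COCCl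
Why: Threefold Williamson-type O-alkylation of the phenoxides with the hard electrophile MOMCl; MOM is chosen because it directs ortho-lithiation later and leaves under mild acid.

Step 10
Reactants: 15 1,3,5-tris(methoxymethoxy)benzene
Product: 16 2-bromo-1,3,5-tris(methoxymethoxy)benzene
Conditions: NBS (1.0 equiv), CH2Cl2, −78 to 0 °C
Reagents that add atoms: N-bromosuccinimide, O=C1CCC(=O)N1Br
Why: Electrophilic aromatic bromination of the highly activated ring; the three ring positions are equivalent, and one equivalent of NBS at low temperature should stop at the monobromide.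

Step 11
Reactants: 13 4α-hydroxy-4β,10β-dimethyl-1-methylene-5α-decalin-7-carbonitrile; 16 2-bromo-1,3,5-tris(methoxymethoxy)benzene
Product: 18 4α-hydroxy-4β,10β-dimethyl-1β-[2,4,6-tris(methoxymethoxy)benzyl]-5α-decalin-7-carbonitrile (C7 epimer mixture), via B-alkyl-9-BBN borane 17 (not isolated)
Conditions: 9-BBN (2.5 equiv), THF, 0 to 50 °C; then aq. K3PO4, 16, Pd(OAc)2 (5 mol %), SPhos (10 mol %), THF/H2O, 65 °C
Reagents that add atoms: none
Why: Hydroboration with 9-BBN puts boron on the CH2 and delivers hydrogen to C1 from the α face, opposite the axial C10 methyl that covers the β face of the alkene, which sets C1 with its CH2 substituent β (equatorial); the B-alkyl Suzuki–Miyaura coupling then joins the primary alkylborane to the di-ortho-substituted aryl bromide without touching C1.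

Step 12
Reactants: 18 4α-hydroxy-4β,10β-dimethyl-1β-[2,4,6-tris(methoxymethoxy)benzyl]-5α-decalin-7-carbonitrile
Product: 20 7β-acetyl-4β,10β-dimethyl-1β-[2,4,6-tris(methoxymethoxy)benzyl]-5α-decalin-4α-ol, via ketimine 19 (not isolated)
Conditions: MeLi (4 equiv), Et2O/THF, 0 °C to rt; aq. AcOH, rt; then NaOMe (cat.), MeOH, rt
Reagents that add atoms: methyllithium, [Li]C; water, O
Why: Addition of methyllithium to the nitrile gives the ketimine 19, mild acid hydrolyses it to the methyl ketone, and base equilibration through the C7 enolate should place the acetyl group equatorial (7β), which sets the C7 stereocentre; the minor axial epimer can be separated and equilibrated again.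

Step 13
Reactants: 20 7β-acetyl-4β,10β-dimethyl-1β-[2,4,6-tris(methoxymethoxy)benzyl]-5α-decalin-4α-ol
Product: 21 7β-isopropenyl-4β,10β-dimethyl-1β-[2,4,6-tris(methoxymethoxy)benzyl]-5α-decalin-4α-ol
Conditions: Ph3PCH3Br (3 equiv), KHMDS (2.8 equiv), THF, 0 °C to rt
Reagents that add atoms: methyltriphenylphosphonium bromide, C[P+](c1ccccc1)(c1ccccc1)c1ccccc1.[Br-]
Why: Wittig methylenation of the unhindered methyl ketone gives the isopropenyl group; any enolisation at C7 returns to the equatorial ketone, so the 7β configuration should be kept.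

Step 14
Reactants: 21 7β-isopropenyl-4β,10β-dimethyl-1β-[2,4,6-tris(methoxymethoxy)benzyl]-5α-decalin-4α-ol
Product: 23 1β-[3-(1-hydroxy-2-methylpropyl)-2,4,6-tris(methoxymethoxy)benzyl]-7β-isopropenyl-4β,10β-dimethyl-5α-decalin-4α-ol (carbinol epimers), via aryllithium 22 (not isolated)
Conditions: n-BuLi (2.2 equiv), THF, −20 to 0 °C; then i-PrCHO, −78 °C; H2O
Reagents that add atoms: isobutyraldehyde, CC(C)C=O
Why: Directed ortho-metalation: after the hydroxyl is deprotonated, n-BuLi removes one of the two equivalent ring hydrogens, each flanked by two MOM ethers, and the aryllithium adds 1,2 to isobutyraldehyde; the new carbinol centre is uncontrolled and is erased in step 16.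

Step 15
Reactants: 23 1β-[3-(1-hydroxy-2-methylpropyl)-2,4,6-tris(methoxymethoxy)benzyl]-7β-isopropenyl-4β,10β-dimethyl-5α-decalin-4α-ol
Product: 25 1β-[3-formyl-5-(1-hydroxy-2-methylpropyl)-2,4,6-tris(methoxymethoxy)benzyl]-7β-isopropenyl-4β,10β-dimethyl-5α-decalin-4α-ol, via aryllithium 24 (not isolated)
Conditions: n-BuLi (3.5 equiv), THF, −20 to 0 °C; then DMF, −78 to 0 °C; H2O
Reagents that add atoms: N,N-dimethylformamide, CN(C)C=O
Why: A second directed ortho-metalation at the last ring hydrogen, again between two MOM ethers, followed by formylation with DMF gives the aryl aldehyde after aqueous collapse of the hemiaminal.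

Step 16
Reactants: 25 1β-[3-formyl-5-(1-hydroxy-2-methylpropyl)-2,4,6-tris(methoxymethoxy)benzyl]-7β-isopropenyl-4β,10β-dimethyl-5α-decalin-4α-ol
Product: 26 1β-[3-formyl-5-isobutyryl-2,4,6-tris(methoxymethoxy)benzyl]-7β-isopropenyl-4β,10β-dimethyl-5α-decalin-4α-ol
Conditions: Dess–Martin periodinane, NaHCO3, CH2Cl2, rt
Reagents that add atoms: none
Why: Dess–Martin oxidation of the secondary benzylic alcohol to the aryl isopropyl ketone; the tertiary alcohol, the aldehyde and the isopropenyl group should not react, and the bicarbonate buffer protects the MOM ethers.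

Step 17
Reactants: 26 1β-[3-formyl-5-isobutyryl-2,4,6-tris(methoxymethoxy)benzyl]-7β-isopropenyl-4β,10β-dimethyl-5α-decalin-4α-ol
Product: 27 CNP0498016.1
Conditions: HCl (1.25 M in MeOH), rt
Reagents that add atoms: none
Why: Acid-catalysed acetal solvolysis (MOM cleavage by transacetalisation to methanol), fast for aryl MOM ethers ortho to a carbonyl, under conditions expected to be too mild to ionise the unactivated tertiary alcohol or add to the isopropenyl group; all stereocentres are unchanged.

**Compound list**

1 | methyl vinyl ketone | C=CC(C)=O | starting material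
2 | triisopropylsilyl triflate | CC(C)[Si](OS(=O)(=O)C(F)(F)F)(C(C)C)C(C)C | starting material
3 | 2-(triisopropylsilyloxy)buta-1,3-diene | C=CC(=C)O[Si](C(C)C)(C(C)C)C(C)C | intermediate
4 | 2-methoxy-5-methyl-1,4-benzoquinone | COC1=CC(=O)C(C)=CC1=O | starting material
5 | cis-fused adduct, (4aR,8aS)-2-methoxy-4a-methyl-7-(triisopropylsilyloxy)-4a,5,8,8a-tetrahydronaphthalene-1,4-dione (10β-methyl, 5β-H) | CC(C)[Si](C(C)C)(C(C)C)OC1=CC[C@@]2(C)C(=O)C=C(OC)C(=O)[C@H]2C1 | intermediate (not isolated)
6 | trans-fused ene-dione silyl enol ether, (4aR,8aR)-2-methoxy-4a-methyl-7-(triisopropylsilyloxy)-4a,5,8,8a-tetrahydronaphthalene-1,4-dione (10β-methyl, 5α-H) | CC(C)[Si](C(C)C)(C(C)C)OC1=CC[C@@]2(C)C(=O)C=C(OC)C(=O)[C@@H]2C1 | intermediate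
7 | 3-methoxy-10β-methyl-7-(triisopropylsilyloxy)-5α-Δ7-octalin-1,4-dione (C3 epimers) | CC(C)[Si](C(C)C)(C(C)C)OC1=CC[C@@]2(C)C(=O)CC(OC)C(=O)[C@@H]2C1 | intermediate (not isolated)
8 | 10β-methyl-7-(triisopropylsilyloxy)-5α-Δ7-octalin-1,4-dione | CC(C)[Si](C(C)C)(C(C)C)OC1=CC[C@@]2(C)C(=O)CCC(=O)[C@@H]2C1 | intermediate
9 | 10β-methyl-4-methylene-7-(triisopropylsilyloxy)-5α-Δ7-octalin-1-one | CC(C)[Si](C(C)C)(C(C)C)OC1=CC[C@@]2(C)C(=O)CCC(=C)[C@@H]2C1 | intermediate
10 | 10β-methyl-4-methylene-5α-decalin-1,7-dione | O=C1CC[C@@]2(C)C(=O)CCC(=C)[C@@H]2C1 | intermediate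
11 | 4α-hydroxy-4β,10β-dimethyl-5α-decalin-1,7-dione | O=C1CC[C@@]2(C)C(=O)CC[C@@](C)(O)[C@@H]2C1 | intermediate
12 | 4α-hydroxy-4β,10β-dimethyl-1-oxo-5α-decalin-7-carbonitrile (C7 epimer mixture) | N#CC1CC[C@@]2(C)C(=O)CC[C@@](C)(O)[C@@H]2C1 | intermediate
13 | 4α-hydroxy-4β,10β-dimethyl-1-methylene-5α-decalin-7-carbonitrile (C7 epimer mixture) | N#CC1CC[C@@]2(C)C(=C)CC[C@@](C)(O)[C@@H]2C1 | intermediate
14 | phloroglucinol | Oc1cc(O)cc(O)c1 | starting material
15 | 1,3,5-tris(methoxymethoxy)benzene | COCOc1cc(OCOC)cc(OCOC)c1 | intermediate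
16 | 2-bromo-1,3,5-tris(methoxymethoxy)benzene | COCOc1cc(OCOC)c(Br)c(OCOC)c1 | intermediate
17 | 1β-(9-borabicyclo[3.3.1]nonan-9-ylmethyl)-4α-hydroxy-4β,10β-dimethyl-5α-decalin-7-carbonitrile | N#CC1CC[C@@]2(C)[C@H](CB3C4CCCC3CCC4)CC[C@@](C)(O)[C@@H]2C1 | intermediate (not isolated)
18 | 4α-hydroxy-4β,10β-dimethyl-1β-[2,4,6-tris(methoxymethoxy)benzyl]-5α-decalin-7-carbonitrile (C7 epimer mixture) | N#CC1CC[C@@]2(C)[C@H](Cc3c(OCOC)cc(OCOC)cc3OCOC)CC[C@@](C)(O)[C@@H]2C1 | intermediate
19 | C7 methyl ketimine of 18 (formed as its N-lithio salt) | CC(=N)C1CC[C@@]2(C)[C@H](Cc3c(OCOC)cc(OCOC)cc3OCOC)CC[C@@](C)(O)[C@@H]2C1 | intermediate (not isolated)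
20 | 7β-acetyl-4β,10β-dimethyl-1β-[2,4,6-tris(methoxymethoxy)benzyl]-5α-decalin-4α-ol | CC(=O)[C@@H]1CC[C@@]2(C)[C@H](Cc3c(OCOC)cc(OCOC)cc3OCOC)CC[C@@](C)(O)[C@@H]2C1 | intermediate
21 | 7β-isopropenyl-4β,10β-dimethyl-1β-[2,4,6-tris(methoxymethoxy)benzyl]-5α-decalin-4α-ol | C=C(C)[C@@H]1CC[C@@]2(C)[C@H](Cc3c(OCOC)cc(OCOC)cc3OCOC)CC[C@@](C)(O)[C@@H]2C1 | intermediate
22 | dilithio derivative of 21 (C4 lithium alkoxide, aryl C–Li between two MOM ethers) | C=C(C)[C@@H]1CC[C@@]2(C)[C@H](Cc3c(OCOC)cc(OCOC)c([Li])c3OCOC)CC[C@@](C)(O[Li])[C@@H]2C1 | intermediate (not isolated)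
23 | 1β-[3-(1-hydroxy-2-methylpropyl)-2,4,6-tris(methoxymethoxy)benzyl]-7β-isopropenyl-4β,10β-dimethyl-5α-decalin-4α-ol (carbinol epimers) | C=C(C)[C@@H]1CC[C@@]2(C)[C@H](Cc3c(OCOC)cc(OCOC)c(C(O)C(C)C)c3OCOC)CC[C@@](C)(O)[C@@H]2C1 | intermediate
24 | trilithio derivative of 23 (two lithium alkoxides, aryl C–Li at the last ring position) | C=C(C)[C@@H]1CC[C@@]2(C)[C@H](Cc3c(OCOC)c([Li])c(OCOC)c(C(O[Li])C(C)C)c3OCOC)CC[C@@](C)(O[Li])[C@@H]2C1 | intermediate (not isolated)
25 | 1β-[3-formyl-5-(1-hydroxy-2-methylpropyl)-2,4,6-tris(methoxymethoxy)benzyl]-7β-isopropenyl-4β,10β-dimethyl-5α-decalin-4α-ol | C=C(C)[C@@H]1CC[C@@]2(C)[C@H](Cc3c(OCOC)c(C=O)c(OCOC)c(C(O)C(C)C)c3OCOC)CC[C@@](C)(O)[C@@H]2C1 | intermediate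
26 | 1β-[3-formyl-5-isobutyryl-2,4,6-tris(methoxymethoxy)benzyl]-7β-isopropenyl-4β,10β-dimethyl-5α-decalin-4α-ol | C=C(C)[C@@H]1CC[C@@]2(C)[C@H](Cc3c(OCOC)c(C=O)c(OCOC)c(C(=O)C(C)C)c3OCOC)CC[C@@](C)(O)[C@@H]2C1 | intermediate
27 | CNP0498016.1 | C=C(C)[C@@H]1CC[C@@]2(C)[C@H](Cc3c(O)c(C=O)c(O)c(C(=O)C(C)C)c3O)CC[C@@](C)(O)[C@@H]2C1 | target

**Step count**

Total steps: 17. Longest linear sequence: 15 (steps 1–8 and 11–17; steps 9 and 10 make the aryl bromide).

**Steps most likely to fail**

Step 2. The catalyst may discriminate the two faces of this particular quinone poorly, so that 6 would be obtained with low enantiomeric purity. The fallback replaces catalyst control by a removable chiral alkoxy group; it sets out from 4 and returns at 8. Acid-catalysed alkoxy exchange of 4 with (1R,2S,5R)-menthol (cat. TsOH, toluene, removal of methanol) should give 2-menthyloxy-5-methyl-1,4-benzoquinone F1. A BF3·OEt2-promoted Diels–Alder reaction of F1 with 3, then DBU epimerisation, should give the trans adduct as two diastereomers that differ in the ring-fusion configuration. The one with the ring fusion of 6, the menthyloxy ene-dione F2, would be separated by crystallisation or chromatography. SmI2 under the conditions of step 3 cleaves the menthyloxy group as it does the methoxy group and gives 8.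

Step 11. Transmetalation of the β-branched primary alkylborane to an arylpalladium species crowded by two ortho MOM ethers may be slower than protodeboronation and reduction of the aryl bromide. The fallback builds the same bond by carbonyl addition; it sets out from 17 and returns at 18. Oxidation of 17 with NaBO3·4H2O should give the primary alcohol F3, and Dess–Martin oxidation the aldehyde F4; a trace of DBU would equilibrate C1 to the equatorial epimer if the hydroboration had been unselective. 2,4,6-Tris(methoxymethoxy)phenyllithium F5, made from 15 with n-BuLi, adds to F4 at −78 °C to give the benzylic carbinol F6. Ionic hydrogenation with Et3SiH and a little TFA at −40 °C removes the benzylic hydroxyl through the tris-alkoxybenzyl cation and gives 18; that cation should form far more readily than the MOM ethers or the tertiary alcohol ionise.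

Step 6. Trapping of the planar C4 radical by oxygen may show poor facial selectivity and give much of the 4β-hydroxy epimer. The fallback uses a concerted oxygen transfer instead; it sets out from 10 and returns at 11. Dimethyldioxirane should approach the exocyclic alkene from the α face, away from the C10 methyl, to give the spiro-epoxide F7. LiAlH4 opens the epoxide at its CH2 carbon and reduces both ketones to the triol F8. Dess–Martin oxidation of the two secondary alcohols returns the diketone 11.

**Further compounds**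

F1 | step 2 | 2-[(1R,2S,5R)-menthyloxy]-5-methyl-1,4-benzoquinone | CC1=CC(=O)C(O[C@@H]2C[C@H](C)CC[C@H]2C(C)C)=CC1=O
F2 | step 2 | trans-fused menthyloxy ene-dione (menthyloxy analogue of 6) | CC(C)[Si](C(C)C)(C(C)C)OC1=CC[C@@]2(C)C(=O)C=C(O[C@@H]3C[C@H](C)CC[C@H]3C(C)C)C(=O)[C@@H]2C1
F3 | step 11 | 4α-hydroxy-1β-(hydroxymethyl)-4β,10β-dimethyl-5α-decalin-7-carbonitrile | N#CC1CC[C@@]2(C)[C@H](CO)CC[C@@](C)(O)[C@@H]2C1
F4 | step 11 | 1β-formyl-4α-hydroxy-4β,10β-dimethyl-5α-decalin-7-carbonitrile | N#CC1CC[C@@]2(C)[C@H](C=O)CC[C@@](C)(O)[C@@H]2C1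
F5 | step 11 | 2,4,6-tris(methoxymethoxy)phenyllithium | [Li]c1c(OCOC)cc(OCOC)cc1OCOC
F6 | step 11 | 4α-hydroxy-1β-{hydroxy[2,4,6-tris(methoxymethoxy)phenyl]methyl}-4β,10β-dimethyl-5α-decalin-7-carbonitrile | N#CC1CC[C@@]2(C)[C@H](C(O)c3c(OCOC)cc(OCOC)cc3OCOC)CC[C@@](C)(O)[C@@H]2C1
F7 | step 6 | 4α,15-spiro-epoxide of 10 (oxygen α, CH2 β) | O=C1CC[C@@]2(C)C(=O)CC[C@@]3(OC3)[C@@H]2C1
F8 | step 6 | 4β,10β-dimethyl-5α-decalin-1,4α,7-triol (C1 and C7 carbinol epimers) | OC1CC[C@@]2(C)C(O)CC[C@@](C)(O)[C@@H]2C1
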